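**Assumptions (one line each)**
- (R)-4-Methylcyclopent-2-en-1-one (1) and (2E)-3-methylpenta-2,4-dien-1-ol (8) are bought. If needed, 1 comes from commercial (S)-3-methylcyclopentanone by Saegusa–Ito oxidation of its kinetic silyl enol ether. Neither is counted in the step total.
- The acid is never esterified except in the Claisen substrate, because a hindered acid on a quaternary carbon next to another quaternary carbon could not be re-hydrolysed.

**Retrosynthesis**
1. The (E,E)-4-phenylbutadienyl group comes last, by Heck coupling of (E)-β-bromostyrene (12, aromatic feedstock) onto a vinyl group on the quaternary carbon.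
2. KEY STEP: ring 2 (cyclohexene, C=C next to the quaternary centres) is closed by a desymmetrizing ring-closing metathesis (RCM). The symmetry broken is that of a gem-divinyl quaternary carbon, and one vinyl closes onto the isopropenyl group on ring 1.
3. The vicinal quaternary pair comes from an Ireland–Claisen rearrangement of a cyclopentenyl-propionate ester of 3-methylpenta-2,4-dien-1-ol.
4. Ring 1 comes from (R)-4-methylcyclopentenone (conjugate addition–alkylation, enol triflate, Et coupling). Ring 1 is therefore formed first and ring 2 last.

**Route**

**Step 1**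
Reactants: 1 (R)-4-methylcyclopent-2-en-1-one; 2 isopropenylmagnesium bromide; 3 methyl 2-(triflyloxy)propanoate.
Product: 4, 4-methyl-3-isopropenyl-2-[1-(methoxycarbonyl)ethyl]cyclopentan-1-one (3,4-trans and 2,3-trans; 4R).
Conditions: 2, CuBr·SMe2, THF, –78 °C; then HMPA, 3, –78 → –30 °C.
Reagents that add atoms: 2 (CC(=C)[Mg]Br); 3 (CC(OS(=O)(=O)C(F)(F)F)C(=O)OC).
Why: This is a Noyori-type three-component coupling. The cuprate adds anti to the C4 methyl, which sets Ca. The enolate is then alkylated trans to the new 3-substituent, which sets Cb. The new CH(Me)CO2Me centre forms as an epimeric mixture, which is erased in step 6.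

**Step 2**
Reactants: 4.
Product: 5, the enol triflate: 3-methyl-4-isopropenyl-5-[1-(methoxycarbonyl)ethyl]cyclopent-1-en-1-yl triflate.
Conditions: KHMDS, THF, –78 °C; then PhNTf2.
Reagents that add atoms: PhNTf2 (O=S(=O)(N(c1ccccc1)S(=O)(=O)C(F)(F)F)C(F)(F)F).
Why: Kinetic deprotonation at the unsubstituted α′-CH2 puts the C1=C3 alkene where the target needs it. The ester is less acidic than the ketone, so it is untouched, and no stereocentre is epimerized.

**Step 3**
Reactants: 5.
Product: 6, methyl 2-[2-ethyl-4-methyl-5-(prop-1-en-2-yl)cyclopent-2-en-1-yl]propanoate (ring centres as in 4).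
Conditions: EtMgBr, Fe(acac)3 (5 mol%), THF/NMP, 0 °C.
Reagents that add atoms: EtMgBr (CC[Mg]Br).
Why: Fürstner iron-catalysed Kumada coupling puts the ethyl group on the enol-triflate carbon without β-hydride problems, and the ester survives because the coupling is fast at 0 °C.

**Step 4**
Reactants: 6.
Product: 7, the corresponding propanoic acid.
Conditions: LiOH, THF/MeOH/H2O, rt.
Reagents that add atoms: water (O).
Why: Saponification of an unhindered secondary methyl ester. Ca and Cb are not acidic, so no ring centre is scrambled.

**Step 5**
Reactants: 7; 8 (2E)-3-methylpenta-2,4-dien-1-ol.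
Product: 9, the (2E)-3-methylpenta-2,4-dienyl ester of 7.
Conditions: EDC·HCl, DMAP, CH2Cl2, 0 °C → rt.
Reagents that add atoms: none.
Why: Steglich esterification under neutral conditions, so the acid-sensitive dienol survives and no stereocentre is touched.

**Step 6**
Reactants: 9.
Product: 10, 2-[cyclopentenyl]-2,3-dimethyl-3-vinylpent-4-enoic acid, with the cyclopentene as in 7 and the new B centre (C2 of the acid) set.
Conditions: LDA, THF, –78 °C; TBSCl, HMPA; warm to 65 °C; then 1 M HCl/THF.
Reagents that add atoms: none (the silyl group is removed on work-up).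
Why: Ireland–Claisen rearrangement of the silyl ketene acetal through a chair transition state.
Proposed new method: this extends Ireland–Claisen to a tetrasubstituted ketene acetal plus a γ,γ-disubstituted dienyl allyl partner, forming two adjacent quaternary centres. The enolate face is expected to be attacked anti to the bulkier Ca side, like a Felkin-type model. The alkene geometry of 8 is irrelevant because both termini become identical vinyl groups, so carbon A is prochiral and the gem-divinyl unit is the symmetric precursor for step 7.

**Step 7 (KEY STEP)**
Reactants: 10.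
Product: 11, the bicyclic acid with an exocyclic vinyl: 3-ethyl-1,4,5,7-tetramethyl-5-vinyl-3a,4,5,7a-tetrahydro-1H-indene-4-carboxylic acid, trans-fused, 1R.
Conditions: Hoveyda–Grubbs II (10 mol%), toluene (3 mM), 80 °C, with benzoquinone.
Reagents that add atoms: none (ethylene is lost).
Why: Ring-closing metathesis of the isopropenyl group with one of the two enantiotopic/diastereotopic vinyl groups on carbon A forms the trisubstituted C2′=C3′ alkene. The choice of vinyl sets A.
Proposed new method: this is a diastereoselective desymmetrizing RCM next to two quaternary centres. The closing vinyl is chosen because its closure leaves the remaining vinyl axial and anti to the axial B-methyl in a trans-fused chair, as in the target. The closest known chemistry is desymmetrizing gem-divinyl RCM in terpene synthesis. Expect only a modest bias (≈2:1), so the A epimers will probably need chromatographic separation.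

**Step 8**
Reactants: 11; 12 (E)-β-bromostyrene.
Product: 13, 22-nor-zyggomphic acid B.
Conditions: Pd(OAc)2 (10 mol%), nBu4NCl, NaHCO3, DMF, 60 °C.
Reagents that add atoms: none.
Why: Jeffery-type Heck coupling occurs selectively at the monosubstituted vinyl. Migratory insertion puts the styryl group on the terminal carbon, and syn β-hydride elimination gives the (E,E)-aryldiene. The free carboxylate is tolerated, the trisubstituted ring alkenes are inert, and no ring stereocentre is changed.

**Compound list**

| # | Name | SMILES | Role |
|---|---|---|---|
| 1 | (R)-4-methylcyclopent-2-en-1-one | C[C@@H]1CC(=O)C=C1 | starting material |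
| 2 | isopropenylmagnesium bromide | CC(=C)[Mg]Br | starting material |
| 3 | methyl 2-(triflyloxy)propanoate | CC(OS(=O)(=O)C(F)(F)F)C(=O)OC | starting material |
| 4 | 4-methyl-3-isopropenyl-2-[1-(methoxycarbonyl)ethyl]cyclopentanone | O=C1C[C@@H](C)[C@H](C(C)=C)[C@H]1C(C)C(=O)OC | intermediate |
| 5 | enol triflate of 4 | FC(F)(F)S(=O)(=O)OC1=C[C@@H](C)[C@H](C(C)=C)[C@H]1C(C)C(=O)OC | intermediate |
| 6 | methyl 2-[2-ethyl-4-methyl-5-isopropenylcyclopent-2-en-1-yl]propanoate | CCC1=C[C@@H](C)[C@H](C(C)=C)[C@H]1C(C)C(=O)OC | intermediate |
| 7 | corresponding propanoic acid | CCC1=C[C@@H](C)[C@H](C(C)=C)[C@H]1C(C)C(=O)O | intermediate |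
| 8 | (2E)-3-methylpenta-2,4-dien-1-ol | C=C/C(C)=C/CO | starting material |
| 9 | (2E)-3-methylpenta-2,4-dienyl ester of 7 | CCC1=C[C@@H](C)[C@H](C(C)=C)[C@H]1C(C)C(=O)OC/C=C(\C)C=C | intermediate |
| 10 | gem-divinyl acid (Claisen product) | CCC1=C[C@@H](C)[C@H](C(C)=C)[C@H]1[C@@](C)(C(=O)O)C(C)(C=C)C=C | intermediate |
| 11 | bicyclic vinyl acid (RCM product) | CCC1=C[C@@H](C)[C@@H]2C(C)=C[C@](C)(C=C)[C@](C)(C(=O)O)[C@@H]12 | intermediate |
| 12 | (E)-β-bromostyrene | Br/C=C/c1ccccc1 | starting material |
| 13 | 22-nor-zyggomphic acid B (1R at the CHMe carbon) | CCC1=C[C@@H](C)[C@@H]2C(C)=C[C@](C)(/C=C/C=C/c3ccccc3)[C@](C)(C(=O)O)[C@@H]12 | target |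

**Totals:** 8 steps; longest linear sequence 8 steps (1 → 4 → 5 → 6 → 7 → 9 → 10 → 11 → 13).

**Three steps most likely to fail**
1. **Step 6 (Claisen forming vicinal quaternary centres; B face selectivity).**
   Fallback: a type-1 intramolecular Diels–Alder of an HWE-assembled trienone. This builds ring 2, both quaternary centres and the trans-fused hydrindanone at once. The ketone is then converted to the ethyl alkene by enol triflate formation and Et coupling.
2. **Step 7 (congested, desymmetrizing RCM; about 1:1 dr at A possible).**
   Fallback: run the Claisen with the (E)-styryl dienol PhCH=CH–CH(OH)–CH=C(Me)–CH=CH2. Chair-transition-state control then sets A and installs the dienyl group, and RCM only closes the ring using the vinyl group.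
3. **Step 8 (Heck on a neopentylic vinyl; risk of Pd–H alkene isomerization).**
   Fallback: cross-metathesis with (E)-1-phenylbuta-1,3-diene, or oxidative cleavage of the vinyl group followed by HWE with diethyl cinnamylphosphonate.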